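Numbering used throughout: **1** pent-4-enoic acid, **2** pivaloyl chloride, **3** (R)-4-benzyl-2-oxazolidinone, **4** mixed anhydride, **5** pentenoyl imide, **6** lithium enolate, **7** coupled bis-imide, **8** diallyl diol, **9** diallyl dipivalate, **10** dipropenyl dipivalate, **11** dialdehyde, **12** bis-acetal, **13** 2,6-dimethoxyphenol, **14** mono-C-aryl acetal, **15** dipivalate of the target, **16** target.

## Analysis of the target

Compound 16 has one tetrahydrofuran ring (O-1, C-2 to C-5). C-2 and C-5 each carry a 4-hydroxy-3,5-dimethoxyphenyl group, and C-3 and C-4 each carry a hydroxymethyl arm. The SMILES reads as (2R,3S,4S,5R). The four contiguous centres alternate up, down, up, down, so every vicinal pair is trans, the 2,5-pair is trans, and a C2 axis runs through O-1 and the midpoint of C-3–C-4. Only two centres are therefore independent, and the all-trans array is the least crowded of the isomers that share the trans C-3/C-4 pair.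

The sensitive groups are the two electron-rich free phenols (air oxidation, quinone methide formation) and the two ring C–O bonds, which are para-hydroxybenzylic ethers and ionise in acid. A cation at C-2 or C-5 can be captured by the arm oxygen on the remote ring carbon, which fuses a second oxolane, or by an ortho carbon of the other aryl ring, which closes a tetralin. Acid and the free diol must therefore never meet.

The hard parts are the absolute configuration at C-3/C-4, in a molecule with no resident chiral handle, and the handling of two configurationally labile benzylic centres. The plan rests on one feature. C-2 and C-5 are each bonded to O-1 and to the carbon para to the hydroxyl of a 2,6-dimethoxyphenol. Without the aryl groups they are the acetal carbons of a 2,5-dialkoxytetrahydrofuran, and the aryl groups are that phenol acting as a carbon nucleophile.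

## Retrosynthetic reasoning

**16 ⇒ 15.** Only the two acyl–oxygen bonds of the arm esters are cut. The arms must be masked whenever acid is present. The oxygen of the C-4 arm lies five atoms from C-2, and that of the C-3 arm five atoms from C-5, so either would trap a benzylic cation and fuse a second ring across C-3–C-4. An ester oxygen is too poor a nucleophile for that. Pivalate neither migrates nor hydrolyses on the way, and its carbonyl can shield the cis face of the adjacent cation. The forward step must free two primary alcohols without acid.

**15 ⇒ 14 ⇒ 12 + 2 × 13.** The C-2–aryl and C-5–aryl bonds are cut in turn.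
- Removing the aryl groups leaves both carbons at the aldehyde oxidation level and keeps the C2 symmetry, so one operation applied twice does the work.
- The aryl unit arrives as a cheap phenol with all its oxygens in place and no protecting group.
- The two labile benzylic centres are made last, next to fixed centres.
- Cutting a ring C–O bond instead would require two separately made benzylic carbinols and a cyclisation in which four hydroxyl groups compete. Cutting C-2–C-3 would break the symmetry.
- The forward reaction must give C- over O-arylation, reaction at the para carbon, one aryl per carbon, and the trans relationship to the neighbouring arm.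

**12 ⇒ 11 ⇒ 10.** Compound 12 is the methanol adduct of the 1,4-dialdehyde 11. Each formyl carbon is traced to an alkene carbon, because an alkene survives enolate, hydride and acylation chemistry. Two C=C bonds are cut, and the forward step must mask the sensitive dialdehyde as soon as it forms.

**10 ⇒ 9.** No skeletal bond is cut; each double bond moves by one position. Carrying propenyl arms from the start would need a β,γ-unsaturated acyl unit, whose enolate is an extended dienolate with α/γ ambiguity. The allyl arm comes from a simple, well-behaved enolate, and its extra carbon leaves later with the cleaved terminus.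

**9 ⇒ 8 + 2, and 8 ⇒ 7.** These are functional-group changes only. The two imide carbonyl carbons of 7 become the CH2O arms, and reduction releases the auxiliary 3 for reuse.

**7 ⇒ 5 + 5 (through 6).** The C-3–C-4 bond, which lies across the C2 axis, is cut. The two halves are identical, one bond formation sets both independent stereocentres, and any minor isomer is a diastereomer while the auxiliaries remain attached. The forward reaction is an oxidative enolate dimerisation in which each half reacts on the face away from its benzyl group.

**5 ⇒ 1 + 3 (with 2, through 4).** This is the N-acyl bond, formed through a mixed anhydride.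

## Alternatives that were turned down

**Alternative 1:** conjugate addition–aldol on a chiral butenolide.
- **Disconnection:** C-4–C-5 and C-2–C-3 are cut, and both ring C–O bonds are left for later.
- **Forward key step:** lithiated 2-(4-benzyloxy-3,5-dimethoxyphenyl)-1,3-dithiane A2 adds to the β-carbon of (S)-5-(tert-butyldiphenylsilyloxymethyl)furan-2(5H)-one A1, anti to the silyloxymethyl arm. The resulting enolate is trapped by 4-benzyloxy-3,5-dimethoxybenzaldehyde A3, anti to the new substituent, to give the trans,trans lactone A4 in one flask.
- **For:** the three-component union is robust. Each aryl–carbon bond is bought with the aromatic building block, so arene regiochemistry never arises. The benzylated phenols exclude quinone methide chemistry until the end.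
- **Against:**
  - The symmetry of 16 is ignored, since the two aryl-bearing carbons appear at different oxidation levels.
  - The carbinol centre is only weakly controlled.
  - The directing centre must be excised.
  - After A4 there follow dithiane hydrolysis, carbonyl reduction, lactone reduction, desilylation, glycol cleavage, a further reduction, a cycloetherification in which free arm hydroxyls compete, and debenzylation.
- **Comparison:** this plan is stronger on regiochemical certainty and on the predictability of C-3/C-4. The chosen strategy offers instead roughly half the operations, two-directional use of every step after the dimerisation, and no phenol protection.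

**Alternative 2:** palladium-catalysed (3+2) annulation.
- **Disconnection:** O-1–C-2 and C-3–C-4.
- **Forward key step:** a zerovalent palladium catalyst such as Pd2(dba)3 with a phosphine ionises trans-2-(4-benzyloxy-3,5-dimethoxyphenyl)-3-vinyloxirane A5 to a π-allyl alkoxide. The alkoxide adds to dimethyl 2-(4-benzyloxy-3,5-dimethoxybenzylidene)malonate A6, and the malonate anion closes on the internal allyl terminus to give tetrahydrofuran A7.
- **For:** the ring and two bonds form in one catalytic, convergent step.
- **Against:**
  - The acceptor A6 is deactivated by three donor oxygens, so the oxa-Michael step is slow and reversible.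
  - C-5 must come from enantioenriched A5, an acid-labile electron-rich benzylic epoxide that takes several steps to make.
  - C-2 and C-4 must be set relative to C-5 at once, with little intrinsic bias.
  - C-3 emerges quaternary and needs a hot dealkoxycarbonylation followed by stereoselective protonation.
  - The vinyl group needs cleavage and reduction, the ester needs reduction, and both benzyl groups must be removed.
- **Comparison:** this plan is stronger in bond-forming density per step. The chosen route needs no ring closure, builds 16 from identical halves, and places its only real uncertainty in one step rather than across three stereochemical relationships.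

**Alternative 3:** oxygen insertion into a cinnamate photodimer.
- **Disconnection:** both C–O bonds of the ring, traced to a C–C bond of a cyclobutane.
- **Forward key step:** methyl sinapate A8 is photodimerised head-to-head to the all-trans cyclobutane A9. Two-electron oxidation of the bis-phenol (FeCl3 or Ag2O) breaks the bond between the aryl-bearing carbons to give a bis-quinone methide. One water molecule adds, and the new carbinol closes onto the second quinone methide to give diester A10.
- **For:** it is the shortest plan. It exploits the symmetry, needs free phenols rather than protected ones, and leaves only an ester reduction.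
- **Against:**
  - Dimerisation of A8 has no source of absolute configuration, and the all-trans head-to-head isomer is not the usual outcome. A single enantiomer would need a chiral template or a resolution.
  - In the bis-quinone methide the C-3 and C-4 hydrogens are α to an ester and vinylogously acidified. Tautomerisation and cyclisation to a dihydronaphthalene therefore compete and threaten the very centres that must survive.
- **Comparison:** this plan is stronger in step count and atom economy, and equal in the thermodynamic settling of C-2/C-5, which uses the same reversible ionisation. The chosen strategy supplies what it lacks: an auxiliary-defined, purifiable C-3/C-4 pair that carries no acidifying carbonyl during the acid step.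

Key step: step 7

Assumption: the alkene geometry of 10 and the anomeric configurations of 12 and 14 are erased later, so 10 is drawn (E,E) and the anomeric carbons are left undefined.

## Route

Step 1
Reactants: 1 pent-4-enoic acid; 2 pivaloyl chloride; 3 (R)-4-benzyl-2-oxazolidinone
Product: 5 (R)-4-benzyl-3-(pent-4-enoyl)oxazolidin-2-one, via pentenoic pivalic anhydride 4 (not isolated)
Conditions: 1, 2, Et3N, THF, −20 °C; then LiCl, 3, −20 °C → rt
Reagents that add atoms: none
Why: N-acylation of an oxazolidinone through a mixed pivalic anhydride, in which the LiCl/Et3N-activated carbamate nitrogen attacks the less hindered pentenoyl carbonyl of 4. The stereocentre of 3 is not involved.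

Step 2
Reactants: 5 (R)-4-benzyl-3-(pent-4-enoyl)oxazolidin-2-one (two molecules)
Product: 7 (2S,3S)-2,3-diallyl-1,4-bis[(4R)-4-benzyl-2-oxo-1,3-oxazolidin-3-yl]butane-1,4-dione, via lithium Z-enolate 6 (not isolated)
Conditions: LiN(iPr)2, THF, −78 °C; then CuCl2, THF–DMF, −78 → 0 °C
Reagents that add atoms: none
Why: Oxidative homocoupling of an imide lithium enolate, in which divalent copper takes one electron from each chelated Z-enolate and the two α-carbons join. Each half bonds on the face opposite its benzyl group, so the (R)-auxiliary sets both new centres (future C-3 and C-4) as S. The minor isomers are diastereomers and can be removed by crystallisation or chromatography.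

Step 3
Reactants: 7 (2S,3S)-2,3-diallyl-1,4-bis[(4R)-4-benzyl-2-oxo-1,3-oxazolidin-3-yl]butane-1,4-dione
Product: 8 (2S,3S)-2,3-diallylbutane-1,4-diol
Conditions: LiBH4, THF–Et2O, 0 °C → rt
Reagents that add atoms: none
Why: Reductive cleavage of N-acyl oxazolidinones by LiBH4 at the more electrophilic exocyclic carbonyl; a γ-lactone formed after the first reduction would be reduced on to the same diol. Hydride delivery is faster than enolisation, so both centres are kept, and 3 is recovered.

Step 4
Reactants: 8 (2S,3S)-2,3-diallylbutane-1,4-diol; 2 pivaloyl chloride (two molecules)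
Product: 9 (2S,3S)-2,3-diallylbutane-1,4-diyl bis(2,2-dimethylpropanoate)
Conditions: 2, pyridine, DMAP (cat.), CH2Cl2, 0 °C → rt
Reagents that add atoms: none
Why: DMAP-catalysed esterification of two unhindered primary alcohols. No stereocentre is touched.

Step 5
Reactants: 9 (2S,3S)-2,3-diallylbutane-1,4-diyl bis(2,2-dimethylpropanoate)
Product: 10 (2S,3S)-2,3-di[(E)-prop-1-enyl]butane-1,4-diyl bis(2,2-dimethylpropanoate), E/Z mixture acceptable
Conditions: RuHCl(CO)(PPh3)3 (cat.), toluene, 80 °C
Reagents that add atoms: none
Why: Ruthenium hydride catalysed alkene isomerisation (hydrometalation, then β-hydride elimination) moves each terminal alkene one position to the more stable disubstituted alkene. A further shift would need β-hydride elimination at the branched tertiary C–H and is much slower. No carbene is present, so the two allyl arms cannot undergo metathesis.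

Step 6
Reactants: 10 (2S,3S)-2,3-di[(E)-prop-1-enyl]butane-1,4-diyl bis(2,2-dimethylpropanoate)
Product: 12 [(3S,4S)-2,5-dimethoxytetrahydrofuran-3,4-diyl]bis(methylene) bis(2,2-dimethylpropanoate) as an anomer mixture, via dialdehyde 11 (not isolated)
Conditions: O3, CH2Cl2–MeOH, −78 °C; Me2S, −78 °C → rt; then TsOH (cat.), rt; NaHCO3 quench
Reagents that add atoms: ozone, [O-][O+]=O; methanol, CO
Why: Ozonolysis (Criegee mechanism) with neutral sulfide reduction cuts off both propenyl termini, and the 1,4-dialdehyde 11 closes in acidic methanol to the five-membered bis-acetal. No base is present and the formyl groups are masked in the same flask, so the α-centres C-3 and C-4 are kept and pivalate is not eliminated. The anomeric centres do not matter.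

Step 7
Reactants: 12 [(3S,4S)-2,5-dimethoxytetrahydrofuran-3,4-diyl]bis(methylene) bis(2,2-dimethylpropanoate); 13 2,6-dimethoxyphenol (two molecules)
Product: 15 [(2R,3S,4S,5R)-2,5-bis(4-hydroxy-3,5-dimethoxyphenyl)tetrahydrofuran-3,4-diyl]bis(methylene) bis(2,2-dimethylpropanoate), via mono-C-aryl acetal 14 (not isolated)
Conditions: 13 (about 2.2 equiv), BF3·OEt2 (cat.), 4 Å molecular sieves, CH2Cl2, −40 → 0 °C; NaHCO3 quench
Reagents that add atoms: none
Why: BF3 removes one anomeric methoxy group of 12 to leave a ring oxocarbenium ion, the carbon para to the hydroxyl of 13 attacks it and rearomatises to 14, and the same sequence at the second acetal carbon gives 15; an O-aryl acetal formed first is still an acetal and re-ionises until the irreversible C–C bond is made. The closest known reaction type is the Friedel–Crafts aryl C-glycosylation of furanosyl acetals with electron-rich phenols, including its O-to-C rearrangement variant. No ring is closed, since the tetrahydrofuran of 12 is carried through and only C-2–aryl and C-5–aryl are formed. C-2 is controlled by C-3 and C-5 by C-4: the arene approaches each cation anti to the neighbouring pivaloyloxymethyl arm, and this bias is reinforced when the pivalate carbonyl bridges the cis face as a six-membered dioxanium ion. A wrong epimer can still be corrected, because each new ring C–O bond is a para-hydroxybenzylic ether that opens and recloses under the same acid, and the all-trans isomer is the least crowded. Regioselectivity is needed against the two carbons of 13 meta to the hydroxyl, which the methoxy groups activate: the para carbon is the only one conjugated with the in-plane free hydroxyl and the only one flanked by two hydrogens, which matters for a secondary α-branched electrophile, and both ortho carbons are blocked. Chemoselectivity is needed against a second arylation of the same carbon and against the arm oxygens: reclosure of the five-membered ring is intramolecular and should outrun a further phenol when 13 is held near two equivalents at low temperature with catalytic acid and methanol is taken up by the sieves, and the pivalates make the arm oxygens non-nucleophilic. C-3 and C-4 could only be lost by proton loss from the cations to an enol ether or a styrene, which low temperature and the absence of base disfavour.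

Step 8
Reactants: 15 [(2R,3S,4S,5R)-2,5-bis(4-hydroxy-3,5-dimethoxyphenyl)tetrahydrofuran-3,4-diyl]bis(methylene) bis(2,2-dimethylpropanoate)
Product: 16 [(2R,3S,4S,5R)-2,5-bis(4-hydroxy-3,5-dimethoxyphenyl)tetrahydrofuran-3,4-diyl]dimethanol
Conditions: LiAlH4 (excess), THF, 0 °C → rt, under argon; aq. KNaC4H4O6 (potassium sodium tartrate) work-up near pH 7
Reagents that add atoms: none
Why: Hydride reduction of two primary pivalates; the phenols only consume extra hydride as phenoxides, which is harmless at this temperature. The near-neutral work-up keeps acid away from the free diol, so the benzylic ethers do not ionise and all four centres are kept.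

## Compound list

1 | pent-4-enoic acid | C=CCCC(=O)O | starting material
2 | pivaloyl chloride | CC(C)(C)C(Cl)=O | starting material
3 | (R)-4-benzyl-2-oxazolidinone | O=C1OC[C@@H](Cc2ccccc2)N1 | starting material
4 | pent-4-enoic pivalic anhydride | C=CCCC(=O)OC(=O)C(C)(C)C | intermediate
5 | (R)-4-benzyl-3-(pent-4-enoyl)oxazolidin-2-one | C=CCCC(=O)N1C(=O)OC[C@H]1Cc1ccccc1 | intermediate
6 | lithium (Z)-enolate of 5 | C=CC/C=C(\O[Li])N1C(=O)OC[C@H]1Cc1ccccc1 | intermediate
7 | (2S,3S)-2,3-diallyl-1,4-bis[(4R)-4-benzyl-2-oxo-1,3-oxazolidin-3-yl]butane-1,4-dione | O=C([C@@H](CC=C)[C@H](CC=C)C(=O)N1C(=O)OC[C@H]1Cc1ccccc1)N1C(=O)OC[C@H]1Cc1ccccc1 | intermediate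
8 | (2S,3S)-2,3-diallylbutane-1,4-diol | OC[C@@H](CC=C)[C@H](CC=C)CO | intermediate
9 | (2S,3S)-2,3-diallylbutane-1,4-diyl bis(2,2-dimethylpropanoate) | CC(C)(C)C(=O)OC[C@@H](CC=C)[C@H](CC=C)COC(=O)C(C)(C)C | intermediate
10 | (2S,3S)-2,3-di[(E)-prop-1-enyl]butane-1,4-diyl bis(2,2-dimethylpropanoate) | CC(C)(C)C(=O)OC[C@@H](/C=C/C)[C@H](/C=C/C)COC(=O)C(C)(C)C | intermediate
11 | (2S,3S)-2,3-diformylbutane-1,4-diyl bis(2,2-dimethylpropanoate) | CC(C)(C)C(=O)OC[C@@H](C=O)[C@H](C=O)COC(=O)C(C)(C)C | intermediate
12 | [(3S,4S)-2,5-dimethoxytetrahydrofuran-3,4-diyl]bis(methylene) bis(2,2-dimethylpropanoate), anomer mixture | COC1OC(OC)[C@H](COC(=O)C(C)(C)C)[C@H]1COC(=O)C(C)(C)C | intermediate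
13 | 2,6-dimethoxyphenol (syringol) | COc1cccc(OC)c1O | starting material
14 | [(2R,3S,4S)-2-(4-hydroxy-3,5-dimethoxyphenyl)-5-methoxytetrahydrofuran-3,4-diyl]bis(methylene) bis(2,2-dimethylpropanoate), C-5 anomers | COc1cc([C@@H]2OC(OC)[C@H](COC(=O)C(C)(C)C)[C@H]2COC(=O)C(C)(C)C)cc(OC)c1O | intermediate
15 | [(2R,3S,4S,5R)-2,5-bis(4-hydroxy-3,5-dimethoxyphenyl)tetrahydrofuran-3,4-diyl]bis(methylene) bis(2,2-dimethylpropanoate) | COc1cc([C@@H]2O[C@@H](c3cc(OC)c(O)c(OC)c3)[C@H](COC(=O)C(C)(C)C)[C@H]2COC(=O)C(C)(C)C)cc(OC)c1O | intermediate
16 | [(2R,3S,4S,5R)-2,5-bis(4-hydroxy-3,5-dimethoxyphenyl)tetrahydrofuran-3,4-diyl]dimethanol | COc1cc([C@@H]2O[C@@H](c3cc(OC)c(O)c(OC)c3)[C@H](CO)[C@H]2CO)cc(OC)c1O | target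

## Step count and least certain steps

Total step count: 8. Longest linear sequence: 8 steps (1 → 16).

**Step 7 (key step).** Four processes threaten it, in this order of concern.
- **Attack through a methoxy-activated ring carbon instead of the para carbon.** Those positions carry two donor effects against one.
- **Re-ionisation of the new benzylic ether, followed by capture.** The captor may be a further phenol, or an ortho carbon of the aryl ring already installed at the other end, which would close a tetralin. The lability that allows stereochemical correction also opens these C–C sinks.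
- **Attack of the second oxocarbenium ion on the first aryl ring.**
- **Proton loss from the cations**, leading on to loss of methanol and aromatisation of the ring.

The fallback keeps the oxocarbenium arylation but fixes the reacting carbon by a carbon–metal bond and removes the free phenol. It sets out from 13 and 12 and returns at 15. Bromination of 13 (NBS) gives 4-bromo-2,6-dimethoxyphenol F1. Silylation (TBSCl, imidazole) gives (4-bromo-2,6-dimethoxyphenoxy)(tert-butyl)dimethylsilane F2. Mg turnings give the arylmagnesium bromide F3, and ZnBr2 converts it into the arylzinc bromide F4. Separately, 12 is exchanged with benzenesulfinic acid (CaCl2, CH2Cl2) to give [(3S,4S)-2,5-bis(phenylsulfonyl)tetrahydrofuran-3,4-diyl]bis(methylene) dipivalate F5. The organozinc reagent tolerates the esters and displaces both sulfonyl groups, a known substitution of 2-sulfonyl cyclic ethers, anti to the arms, to give the bis(tert-butyldimethylsilyl) ether of 15 F6. Bu4NF then returns 15.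

**Step 2.** The coupling may suffer from α-chlorination by CuCl2 and from simple proton return. The double facial selectivity may also be imperfect, because a radical-type union is less organised than an alkylation.

The fallback builds the two centres one after the other. It sets out from 5 and returns at 8. Alkylation of the sodium enolate of 5 (NaN(SiMe3)2, tert-butyl bromoacetate) on the face away from the benzyl group gives tert-butyl (S)-3-{[(R)-4-benzyl-2-oxooxazolidin-3-yl]carbonyl}hex-5-enoate F7. LiOH/H2O2 gives (S)-2-allyl-4-tert-butoxy-4-oxobutanoic acid F8. Allylation of its dianion (LiN(iPr)2, allyl bromide) gives (2S,3S)-2,3-diallyl-4-tert-butoxy-4-oxobutanoic acid F9. LiAlH4 then gives 8.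

**Step 5.** The double bond may migrate past the propenyl stage into the trisubstituted position, which would erase C-3 or C-4. One arm may also lag behind the other. The product is a 3,4-disubstituted 1,5-diene, so overheating invites a Cope rearrangement.

The fallback replaces migration by ring closure and ring cleavage. It sets out from 9 and returns at 11, and hence at 12 in the same flask. Ring-closing metathesis of 9 (second-generation Grubbs catalyst, CH2Cl2) gives [(1S,2S)-cyclohex-4-ene-1,2-diyl]bis(methylene) dipivalate F10. Br2 gives the trans-4,5-dibromide F11. Double dehydrobromination (DBU, heat) gives [(1S,2S)-cyclohexa-3,5-diene-1,2-diyl]bis(methylene) dipivalate F12. Exhaustive ozonolysis under the conditions of step 6 excises the four-carbon diene unit down to the two formyl carbons of 11.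

**Step 6.** The α-branched β-acyloxy dialdehyde may enolise, which would cause epimerisation, and may lose pivalate by an E1cB pathway before it is masked. A large excess of methanol may push the acetalisation on to the open-chain bis(dimethyl acetal) stage.

The fallback carries the arms through the cleavage as ethers, whose oxygens are far poorer leaving groups, and installs the esters afterwards. It sets out from 8 and returns at 12. TBDPSCl/imidazole gives the bis(tert-butyldiphenylsilyl) ether of 8 F13. RuHCl(CO)(PPh3)3 gives the dipropenyl bis-silyl ether F14. Ozonolysis with Me2S gives the β-silyloxy dialdehyde F15, and catalytic acid in methanol gives the bis-silylated bis-acetal F16. Bu4NF frees [(3S,4S)-2,5-dimethoxytetrahydrofuran-3,4-diyl]dimethanol F17 under basic conditions, in which the acetal carbons cannot exchange with the arm oxygens. Compound 2 with pyridine then gives 12.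

## Further compounds

F1 | step 7 | 4-bromo-2,6-dimethoxyphenol | COc1cc(Br)cc(OC)c1O
F2 | step 7 | (4-bromo-2,6-dimethoxyphenoxy)(tert-butyl)dimethylsilane | COc1cc(Br)cc(OC)c1O[Si](C)(C)C(C)(C)C
F3 | step 7 | [4-(tert-butyldimethylsilyloxy)-3,5-dimethoxyphenyl]magnesium bromide | COc1cc([Mg]Br)cc(OC)c1O[Si](C)(C)C(C)(C)C
F4 | step 7 | [4-(tert-butyldimethylsilyloxy)-3,5-dimethoxyphenyl]zinc bromide | COc1cc([Zn]Br)cc(OC)c1O[Si](C)(C)C(C)(C)C
F5 | step 7 | [(3S,4S)-2,5-bis(phenylsulfonyl)tetrahydrofuran-3,4-diyl]bis(methylene) dipivalate, anomer mixture | O=S(=O)(c1ccccc1)C1OC(S(=O)(=O)c2ccccc2)[C@H](COC(=O)C(C)(C)C)[C@H]1COC(=O)C(C)(C)C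
F6 | step 7 | bis(tert-butyldimethylsilyl) ether of 15 | COc1cc([C@@H]2O[C@@H](c3cc(OC)c(O[Si](C)(C)C(C)(C)C)c(OC)c3)[C@H](COC(=O)C(C)(C)C)[C@H]2COC(=O)C(C)(C)C)cc(OC)c1O[Si](C)(C)C(C)(C)C
F7 | step 2 | tert-butyl (S)-3-{[(R)-4-benzyl-2-oxooxazolidin-3-yl]carbonyl}hex-5-enoate | O=C([C@@H](CC=C)CC(=O)OC(C)(C)C)N1C(=O)OC[C@H]1Cc1ccccc1
F8 | step 2 | (S)-2-allyl-4-tert-butoxy-4-oxobutanoic acid | OC(=O)[C@@H](CC=C)CC(=O)OC(C)(C)C
F9 | step 2 | (2S,3S)-2,3-diallyl-4-tert-butoxy-4-oxobutanoic acid | OC(=O)[C@@H](CC=C)[C@H](CC=C)C(=O)OC(C)(C)C
F10 | step 5 | [(1S,2S)-cyclohex-4-ene-1,2-diyl]bis(methylene) dipivalate | CC(C)(C)C(=O)OC[C@H]1CC=CC[C@@H]1COC(=O)C(C)(C)C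
F11 | step 5 | [(1S,2S)-4,5-dibromocyclohexane-1,2-diyl]bis(methylene) dipivalate, trans-dibromide, C–Br centres not defined because they are lost next | CC(C)(C)C(=O)OC[C@H]1CC(Br)C(Br)C[C@@H]1COC(=O)C(C)(C)C
F12 | step 5 | [(1S,2S)-cyclohexa-3,5-diene-1,2-diyl]bis(methylene) dipivalate | CC(C)(C)C(=O)OC[C@H]1C=CC=C[C@@H]1COC(=O)C(C)(C)C
F13 | step 6 | (2S,3S)-2,3-diallyl-1,4-bis(tert-butyldiphenylsilyloxy)butane | CC(C)(C)[Si](c1ccccc1)(c1ccccc1)OC[C@@H](CC=C)[C@H](CC=C)CO[Si](c1ccccc1)(c1ccccc1)C(C)(C)C
F14 | step 6 | (2S,3S)-2,3-di[(E)-prop-1-enyl]-1,4-bis(tert-butyldiphenylsilyloxy)butane | CC(C)(C)[Si](c1ccccc1)(c1ccccc1)OC[C@@H](/C=C/C)[C@H](/C=C/C)CO[Si](c1ccccc1)(c1ccccc1)C(C)(C)C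
F15 | step 6 | (2S,3S)-2,3-bis(tert-butyldiphenylsilyloxymethyl)butanedial | CC(C)(C)[Si](c1ccccc1)(c1ccccc1)OC[C@@H](C=O)[C@H](C=O)CO[Si](c1ccccc1)(c1ccccc1)C(C)(C)C
F16 | step 6 | (3S,4S)-3,4-bis(tert-butyldiphenylsilyloxymethyl)-2,5-dimethoxytetrahydrofuran, anomer mixture | COC1OC(OC)[C@H](CO[Si](c2ccccc2)(c2ccccc2)C(C)(C)C)[C@H]1CO[Si](c1ccccc1)(c1ccccc1)C(C)(C)C
F17 | step 6 | [(3S,4S)-2,5-dimethoxytetrahydrofuran-3,4-diyl]dimethanol, anomer mixture | COC1OC(OC)[C@H](CO)[C@H]1CO
A1 | alternative 1 | (S)-5-(tert-butyldiphenylsilyloxymethyl)furan-2(5H)-one | O=C1O[C@H](CO[Si](c2ccccc2)(c2ccccc2)C(C)(C)C)C=C1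
A2 | alternative 1 | 2-(4-benzyloxy-3,5-dimethoxyphenyl)-1,3-dithiane | COc1cc(C2SCCCS2)cc(OC)c1OCc1ccccc1
A3 | alternative 1 | 4-benzyloxy-3,5-dimethoxybenzaldehyde | COc1cc(C=O)cc(OC)c1OCc1ccccc1
A4 | alternative 1 | 3,4-trans-4,5-trans lactone carrying the aryl carbinol on C-3, the aryl dithiane on C-4 and the silyloxymethyl arm on C-5 | O=C1O[C@H](CO[Si](c2ccccc2)(c2ccccc2)C(C)(C)C)[C@@H](C2(c3cc(OC)c(OCc4ccccc4)c(OC)c3)SCCCS2)[C@@H]1[C@@H](O)c1cc(OC)c(OCc2ccccc2)c(OC)c1
A5 | alternative 2 | (2S,3S)-2-(4-benzyloxy-3,5-dimethoxyphenyl)-3-vinyloxirane (trans) | C=C[C@@H]1O[C@H]1c1cc(OC)c(OCc2ccccc2)c(OC)c1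
A6 | alternative 2 | dimethyl 2-(4-benzyloxy-3,5-dimethoxybenzylidene)malonate | COC(=O)C(=Cc1cc(OC)c(OCc2ccccc2)c(OC)c1)C(=O)OC
A7 | alternative 2 | dimethyl 2,5-bis(4-benzyloxy-3,5-dimethoxyphenyl)-4-vinyltetrahydrofuran-3,3-dicarboxylate, C-2, C-4 and C-5 as in 16 | COc1cc([C@@H]2O[C@@H](c3cc(OC)c(OCc4ccccc4)c(OC)c3)[C@H](C=C)C2(C(=O)OC)C(=O)OC)cc(OC)c1OCc1ccccc1
A8 | alternative 3 | methyl (E)-sinapate | COC(=O)/C=C/c1cc(OC)c(O)c(OC)c1
A9 | alternative 3 | dimethyl all-trans-3,4-bis(4-hydroxy-3,5-dimethoxyphenyl)cyclobutane-1,2-dicarboxylate (head-to-head dimer) | COc1cc([C@@H]2[C@@H](c3cc(OC)c(O)c(OC)c3)[C@H](C(=O)OC)[C@H]2C(=O)OC)cc(OC)c1O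
A10 | alternative 3 | dimethyl all-trans-2,5-bis(4-hydroxy-3,5-dimethoxyphenyl)tetrahydrofuran-3,4-dicarboxylate | COc1cc([C@@H]2O[C@@H](c3cc(OC)c(O)c(OC)c3)[C@H](C(=O)OC)[C@H]2C(=O)OC)cc(OC)c1O
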